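**Plan**

- Numbering follows the target name: ring A is C1(CH3)=C2H–C3H(OH)–C4H(Br)–C5(CH3)2–C6, ring B is C6–C7H2–C8(Br)=C9(CH3)–C10H2–C11H2, and C6 is the spiro carbon.
- Retrosynthesis: the C1=C2 alkene is moved out to C1=CH2; the C2–C3 bond of ring A is cut (carbonyl-ene) to an α-bromo aldehyde; C4–Br is cut (enamine bromination); the ring B bromoalkene goes back to a ketone; the C5–C6 bond is cut (Nicholas alkylation) to reach (R)-carvone and 2-methylbut-3-yn-2-ol.
- Forward: the carvone ring is ring B from the start. C6 is made quaternary with the whole C5–C4–C3 arm, the isopropenyl group (C1, its methyl, C2) is restored, ring B is finished as the bromoalkene, and ring A is closed last through C2–C3.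
- What makes the closure possible: the isopropenyl group on C6 and the aldehyde carbon C3 are held 1,5 by the two adjacent quaternary carbons C5 and C6. C6 has no hydrogen, so the ene reaction can only take hydrogen from the C1 methyl and can only give the six-membered ring A.
- Stereochemistry: C6 comes from carvone by relay (the cis carbinol at C8 is silylated, the new C5–C6 bond forms anti to it, and the relay centre is then erased). C4 is set by the amine catalyst. C3 is set in the ring closure, trans to bromine.

Key step: step 13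

**Route**

Step 1
Reactants: 1 (R)-(−)-carvone
Product: 2 (1R,5R)-2-methyl-5-(prop-1-en-2-yl)cyclohex-2-en-1-ol (cis-carveol)
Conditions: NaBH4, CeCl3·7H2O, MeOH, −20 → 0 °C
Reagents that add atoms: none
Why: Luche reduction gives 1,2-reduction only, and hydride delivery to the half-chair with the isopropenyl group equatorial should place the new hydroxyl cis to it (1R), which creates the relay centre.

Step 2
Reactants: 2 cis-carveol
Product: 3 tert-butyldimethyl{[(1R,5R)-2-methyl-5-(prop-1-en-2-yl)cyclohex-2-en-1-yl]oxy}silane
Conditions: tert-butyldimethylsilyl chloride, imidazole, DMF, 22 °C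
Reagents that add atoms: tert-butyldimethylsilyl chloride, CC(C)(C)[Si](C)(C)Cl
Why: Standard silylation of a secondary allylic alcohol; no stereocentre is touched, and the bulky ether is the shielding group for step 6.

Step 3
Reactants: 3 silyl ether
Product: 4 1-[(1R,3R)-3-(tert-butyldimethylsilyloxy)-4-methylcyclohex-4-en-1-yl]ethan-1-one
Conditions: OsO4 (2 mol %), NaIO4, 2,6-lutidine, dioxane/H2O, 22 °C
Reagents that add atoms: osmium tetroxide, O=[Os](=O)(=O)=O (catalytic oxygen carrier); sodium periodate, [Na+].[O-]I(=O)(=O)=O (reloads it)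
Why: Lemieux–Johnson cleavage should take the unhindered 1,1-disubstituted alkene and leave the trisubstituted ring alkene, which is flanked by the silyloxy group and a methyl group; the acetyl group makes the ring carbon enolisable.

Step 4
Reactants: 4 methyl ketone
Product: 5 tert-butyldimethyl{[(1R)-2-methyl-5-[1-(trimethylsilyloxy)ethylidene]cyclohex-2-en-1-yl]oxy}silane (E/Z mixture at the exocyclic enol ether)
Conditions: (CH3)3SiCl, NaI, Et3N, MeCN, 22 °C
Reagents that add atoms: chlorotrimethylsilane, C[Si](C)(C)Cl
Why: Silyl enol ether formation under equilibrating conditions (iodotrimethylsilane made in the flask) should give the more substituted, exocyclic enol ether; the old ring stereocentre is flattened on purpose and the silyloxy carbinol carbon remains as the only stereocentre.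

Step 5
Reactants: 6 2-methylbut-3-yn-2-ol
Product: 7 hexacarbonyl[μ-(2-methylbut-3-yn-2-ol)]dicobalt
Conditions: Co2(CO)8, CH2Cl2, 22 °C
Reagents that add atoms: dicobalt octacarbonyl, [C-]#[O+].[C-]#[O+].[C-]#[O+].[C-]#[O+].[C-]#[O+].[C-]#[O+].[C-]#[O+].[C-]#[O+].[Co][Co]
Why: Alkyne complexation with loss of two CO ligands is the standard entry to the Nicholas reaction and makes the tertiary propargylic alcohol ionisable.

Step 6
Reactants: 5 silyl enol ether; 7 hexacarbonyl[μ-(2-methylbut-3-yn-2-ol)]dicobalt
Product: 9 1-[(1R,3R)-3-(tert-butyldimethylsilyloxy)-4-methyl-1-(2-methylbut-3-yn-2-yl)cyclohex-4-en-1-yl]ethan-1-one, via its hexacarbonyldicobalt alkyne complex 8 (not isolated)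
Conditions: BF3·OEt2, CH2Cl2, −78 → −30 °C; then (NH4)2Ce(NO3)6, acetone, −78 → 0 °C
Reagents that add atoms: none
Why: Nicholas reaction: the cobalt-stabilised tertiary propargylic cation alkylates the tetrasubstituted enol ether at the ring carbon and so joins the two quaternary carbons C5 and C6; the silyloxy group, pushed pseudo-axial by allylic strain against the vinyl methyl, covers one face, so the new bond should form trans to it and fix C6, after which the cerium salt removes cobalt.

Step 7
Reactants: 9 alkynyl methyl ketone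
Product: 10 tert-butyldimethyl{[(1R,5S)-2-methyl-5-(2-methylbut-3-yn-2-yl)-5-(prop-1-en-2-yl)cyclohex-2-en-1-yl]oxy}silane
Conditions: (C6H5)3PCH3Br, KOC(CH3)3, toluene, 90 °C
Reagents that add atoms: methyltriphenylphosphonium bromide, C[P+](c1ccccc1)(c1ccccc1)c1ccccc1.[Br-]
Why: Wittig methylenation under forcing conditions is the usual answer to a hindered methyl ketone and rebuilds the isopropenyl group; the propargylic carbon is quaternary, so the alkyne cannot isomerise, and no stereocentre is touched.

Step 8
Reactants: 10 silyl ether enyne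
Product: 11 (5S)-2-methyl-5-(2-methylbut-3-yn-2-yl)-5-(prop-1-en-2-yl)cyclohex-2-en-1-one
Conditions: CrO3, H2SO4, H2O, acetone, 0 → 22 °C
Reagents that add atoms: none
Why: Jones oxidation cleaves the allylic silyl ether and oxidises the alcohol to the enone in one operation; the relay centre is erased and the quaternary carbon stays as the only stereocentre.

Step 9
Reactants: 11 enone
Product: 12 (5S)-2-methyl-5-(2-methylbut-3-yn-2-yl)-5-(prop-1-en-2-yl)cyclohexan-1-one (both C2 epimers)
Conditions: LiBH(s-C4H9)3, THF, −78 °C; aq. NH4Cl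
Reagents that add atoms: none
Why: Conjugate reduction of a β-unsubstituted 2-methylcyclohexenone by the bulky borohydride is well known for carvone itself; the methyl-bearing carbon forms without control, which does not matter because step 10 flattens it.

Step 10
Reactants: 12 ketone
Product: 13 (4S)-2-bromo-1-methyl-4-(2-methylbut-3-yn-2-yl)-4-(prop-1-en-2-yl)cyclohex-1-ene
Conditions: P(OC6H5)3, Br2, Et3N, CH2Cl2, −60 → 40 °C
Reagents that add atoms: bromine, BrBr
Why: Ketone to vinyl bromide conversion by triphenyl phosphite dibromide; loss of the proton from the methyl-bearing carbon should give the tetrasubstituted C8(Br)=C9(CH3) alkene, because the other α-carbon is neopentylic next to C6.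

Step 11
Reactants: 13 bromo enyne
Product: 14 3-[(1S)-3-bromo-4-methyl-1-(prop-1-en-2-yl)cyclohex-3-en-1-yl]-3-methylbutanal
Conditions: [(C5H5)Ru(NCCH3)3]PF6 (5 mol %), 5,5′-bis(trifluoromethyl)-2,2′-bipyridine (5 mol %), H2O, N-methylpyrrolidinone, 25 °C
Reagents that add atoms: water, O
Why: Ruthenium-catalysed anti-Markovnikov hydration of a terminal alkyne through a vinylidene gives the aldehyde C3 and leaves the alkenes alone.

Step 12
Reactants: 14 aldehyde
Product: 15 (2S)-2-bromo-3-[(1S)-3-bromo-4-methyl-1-(prop-1-en-2-yl)cyclohex-3-en-1-yl]-3-methylbutanal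
Conditions: (2R,5R)-2,5-diphenylpyrrolidine (20 mol %), 4,4-dibromo-2,6-di-tert-butylcyclohexa-2,5-dienone, C6H5CO2H (20 mol %), H2O, CH2Cl2/pentane, −40 °C; crude product used at once
Reagents that add atoms: 4,4-dibromo-2,6-di-tert-butylcyclohexa-2,5-dien-1-one, CC(C)(C)C1=CC(Br)(Br)C=C(C(C)(C)C)C1=O
Why: Enamine-catalysed α-bromination of an aldehyde with a quaternary β-carbon; the phenyl group beside the E-enamine blocks one face, so bromine should enter from the other and set C4 as (S) under catalyst control, independent of the remote C6.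

Step 13
Reactants: 15 α-bromo aldehyde
Product: 16 (3S,4S,6S)-4,8-dibromo-5,5,9-trimethyl-1-methylidenespiro[5.5]undec-8-en-3-ol
Conditions: CH3Al(OAr)2 (Ar = 4-bromo-2,6-di-tert-butylphenyl, 2 equiv, made from Al(CH3)3 and 2 ArOH), CH2Cl2, −78 → −40 °C
Reagents that add atoms: none
Why: The aluminium aryloxide binds the aldehyde oxygen, and the terminal carbon of the isopropenyl group (C2) adds to the carbonyl carbon C3 while an allylic hydrogen of the methyl group passes to oxygen; this is a Lewis acid promoted intramolecular carbonyl-ene reaction of type two, whose closest precedent is the aluminium-promoted cyclisation of δ,ε-unsaturated aldehydes to 3-methylenecyclohexanols. Ring A (C1 to C6) closes in the 6-exo-trig mode at the carbonyl, with both alkene carbons C1 and C2 ending inside the ring. The one new stereocentre, C3, is set by C4: bromine sits equatorial and antiperiplanar to the forming bond, and the oxygen is kept off the axial site by the bulk of the aryloxide ligands and by the axial methyl on C5, so hydroxyl and bromine should end trans (3S). The step needs this trans selectivity, retention of the labile C4 centre and reaction at the isopropenyl group only. Low temperature and a non-basic, non-nucleophilic Lewis acid protect C4; the geminal methyls on C5 and the quaternary C6 hold the two ends together; C6 has no hydrogen, so the methyl is the only hydrogen donor; and the bromine-bearing ring B alkene is too electron-poor and too remote to compete.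

Step 14
Reactants: 16 exocyclic alkene
Product: 17 (3S,4S,6S)-4,8-dibromo-1,5,5,9-tetramethylspiro[5.5]undeca-1,8-dien-3-ol (target)
Conditions: Co(C36H52N2O2)Cl [chloro cobalt complex of N,N′-bis(3,5-di-tert-butylsalicylidene)cyclohexane-1,2-diamine, trivalent cobalt] (5 mol %), C6H5SiH3 (5 mol %), benzene, 22 °C
Reagents that add atoms: none
Why: Cobalt hydride hydrogen-atom-transfer isomerisation: reversible hydrogen atom addition to the exocyclic methylene gives the tertiary C1 radical, and hydrogen loss from C2 (the only neighbour besides the methyl that carries hydrogen) should give the more substituted endocyclic C1=C2 alkene without touching C3, C4 or C6.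

**Compound list**

1 | (R)-(−)-carvone, (5R)-2-methyl-5-(prop-1-en-2-yl)cyclohex-2-en-1-one | C=C(C)[C@H]1CC(=O)C(C)=CC1 | starting material
2 | (1R,5R)-2-methyl-5-(prop-1-en-2-yl)cyclohex-2-en-1-ol (cis-carveol) | C=C(C)[C@H]1C[C@@H](O)C(C)=CC1 | intermediate
3 | tert-butyldimethyl{[(1R,5R)-2-methyl-5-(prop-1-en-2-yl)cyclohex-2-en-1-yl]oxy}silane | C=C(C)[C@H]1C[C@@H](O[Si](C)(C)C(C)(C)C)C(C)=CC1 | intermediate
4 | 1-[(1R,3R)-3-(tert-butyldimethylsilyloxy)-4-methylcyclohex-4-en-1-yl]ethan-1-one | CC(=O)[C@H]1C[C@@H](O[Si](C)(C)C(C)(C)C)C(C)=CC1 | intermediate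
5 | tert-butyldimethyl{[(1R)-2-methyl-5-[1-(trimethylsilyloxy)ethylidene]cyclohex-2-en-1-yl]oxy}silane (E/Z mixture) | CC(O[Si](C)(C)C)=C1C[C@@H](O[Si](C)(C)C(C)(C)C)C(C)=CC1 | intermediate
6 | 2-methylbut-3-yn-2-ol | CC(C)(O)C#C | starting material
7 | hexacarbonyl[μ-(2-methylbut-3-yn-2-ol)]dicobalt | CC(C)(O)C#C.[C-]#[O+].[C-]#[O+].[C-]#[O+].[C-]#[O+].[C-]#[O+].[C-]#[O+].[Co][Co] | intermediate
8 | hexacarbonyldicobalt alkyne complex of 9 | CC(=O)[C@@]1(C(C)(C)C#C)C[C@@H](O[Si](C)(C)C(C)(C)C)C(C)=CC1.[C-]#[O+].[C-]#[O+].[C-]#[O+].[C-]#[O+].[C-]#[O+].[C-]#[O+].[Co][Co] | intermediate (not isolated)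
9 | 1-[(1R,3R)-3-(tert-butyldimethylsilyloxy)-4-methyl-1-(2-methylbut-3-yn-2-yl)cyclohex-4-en-1-yl]ethan-1-one (silyloxy trans to the dimethylpropargyl group) | CC(=O)[C@@]1(C(C)(C)C#C)C[C@@H](O[Si](C)(C)C(C)(C)C)C(C)=CC1 | intermediate
10 | tert-butyldimethyl{[(1R,5S)-2-methyl-5-(2-methylbut-3-yn-2-yl)-5-(prop-1-en-2-yl)cyclohex-2-en-1-yl]oxy}silane | C=C(C)[C@@]1(C(C)(C)C#C)C[C@@H](O[Si](C)(C)C(C)(C)C)C(C)=CC1 | intermediate
11 | (5S)-2-methyl-5-(2-methylbut-3-yn-2-yl)-5-(prop-1-en-2-yl)cyclohex-2-en-1-one | C=C(C)[C@@]1(C(C)(C)C#C)CC(=O)C(C)=CC1 | intermediate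
12 | (5S)-2-methyl-5-(2-methylbut-3-yn-2-yl)-5-(prop-1-en-2-yl)cyclohexan-1-one (both C2 epimers) | C=C(C)[C@@]1(C(C)(C)C#C)CC(=O)C(C)CC1 | intermediate
13 | (4S)-2-bromo-1-methyl-4-(2-methylbut-3-yn-2-yl)-4-(prop-1-en-2-yl)cyclohex-1-ene | C=C(C)[C@@]1(C(C)(C)C#C)CC(Br)=C(C)CC1 | intermediate
14 | 3-[(1S)-3-bromo-4-methyl-1-(prop-1-en-2-yl)cyclohex-3-en-1-yl]-3-methylbutanal | C=C(C)[C@@]1(C(C)(C)CC=O)CC(Br)=C(C)CC1 | intermediate
15 | (2S)-2-bromo-3-[(1S)-3-bromo-4-methyl-1-(prop-1-en-2-yl)cyclohex-3-en-1-yl]-3-methylbutanal | C=C(C)[C@@]1(C(C)(C)[C@H](Br)C=O)CC(Br)=C(C)CC1 | intermediate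
16 | (3S,4S,6S)-4,8-dibromo-5,5,9-trimethyl-1-methylidenespiro[5.5]undec-8-en-3-ol | C=C1C[C@H](O)[C@@H](Br)C(C)(C)[C@]12CCC(C)=C(Br)C2 | intermediate
17 | (3S,4S,6S)-4,8-dibromo-1,5,5,9-tetramethylspiro[5.5]undeca-1,8-dien-3-ol | CC1=C[C@H](O)[C@@H](Br)C(C)(C)[C@]12CCC(C)=C(Br)C2 | target

**Step count**

Total step count: 14. Longest linear sequence: 13 (steps 1 to 4 and 6 to 14, from carvone); step 5 is a one-step side branch.

**Steps most likely to fail**

1. Step 13. The ring may close through the ordinary chair in which the aluminium-bound oxygen is axial, which would give the cis alcohol, or the α-bromo aldehyde may lose its C4 configuration by enolisation before it closes. The fallback accepts the cis closure and then inverts C3. From 15, (CH3)2AlCl in CH2Cl2 at −78 °C, the usual chair-type ene closure, should give the cis alcohol (3R,4S,6S)-4,8-dibromo-5,5,9-trimethyl-1-methylidenespiro[5.5]undec-8-en-3-ol F1. A Mitsunobu reaction with 4-nitrobenzoic acid, diisopropyl azodicarboxylate and P(C6H5)3 should invert C3 and give (3S,4S,6S)-4,8-dibromo-5,5,9-trimethyl-1-methylidenespiro[5.5]undec-8-en-3-yl 4-nitrobenzoate F2. Reductive removal of the ester with (i-C4H9)2AlH in toluene at −78 °C avoids a free alkoxide that could displace the neighbouring bromide, and the route is rejoined at 16.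

2. Step 12. The amine may condense only slowly with the neopentylic aldehyde, the α-bromo iminium ion may be trapped by the nearby isopropenyl π bond, and the product may erode at C4 before use. The fallback closes ring A first and brings in bromine and oxygen together afterwards. From 13, [(C6H5)3P]AuN(SO2CF3)2 (monovalent gold, catalytic) in CH2Cl2 should cycloisomerise the 1,5-enyne in the 6-endo mode (the alkene CH2 attacks the alkyne terminus, the tertiary C1 cation loses the C2 proton) to the diene (6S)-8-bromo-1,5,5,9-tetramethylspiro[5.5]undeca-1,3,8-triene F3. N-bromosuccinimide in acetone/water at 0 °C should then put bromine on C4 and water on the allylic C3 by anti addition, which gives the trans bromohydrin and rejoins the route at 17. In this variant only the spiro centre distinguishes the two faces, so the face isomer must be expected and separated.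

3. Step 10. Regiocontrol may be lost if elimination runs toward C7, and hydrogen bromide may add to the isopropenyl group. The fallback fixes the regiochemistry through the enolate. From 11, conjugate reduction with LiBH(s-C4H9)3 and trapping of the regiodefined enolate with N-phenylbis(trifluoromethanesulfonimide) should give (5S)-2-methyl-5-(2-methylbut-3-yn-2-yl)-5-(prop-1-en-2-yl)cyclohex-1-en-1-yl trifluoromethanesulfonate F4. Nickel-catalysed triflate to bromide exchange (Ni(C8H12)2, zerovalent nickel, LiBr, N,N-dimethylacetamide/THF, 22 °C) then rejoins the route at 13.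

**Further compounds**

F1 | step 13 | (3R,4S,6S)-4,8-dibromo-5,5,9-trimethyl-1-methylidenespiro[5.5]undec-8-en-3-ol | C=C1C[C@@H](O)[C@@H](Br)C(C)(C)[C@]12CCC(C)=C(Br)C2
F2 | step 13 | (3S,4S,6S)-4,8-dibromo-5,5,9-trimethyl-1-methylidenespiro[5.5]undec-8-en-3-yl 4-nitrobenzoate | C=C1C[C@H](OC(=O)c3ccc(cc3)[N+](=O)[O-])[C@@H](Br)C(C)(C)[C@]12CCC(C)=C(Br)C2
F3 | step 12 | (6S)-8-bromo-1,5,5,9-tetramethylspiro[5.5]undeca-1,3,8-triene | CC1=CC=CC(C)(C)[C@]12CCC(C)=C(Br)C2
F4 | step 10 | (5S)-2-methyl-5-(2-methylbut-3-yn-2-yl)-5-(prop-1-en-2-yl)cyclohex-1-en-1-yl trifluoromethanesulfonate | C=C(C)[C@@]1(C(C)(C)C#C)CC(OS(=O)(=O)C(F)(F)F)=C(C)CC1
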